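Early on the delta run crept, with 1.4% of the charge as target at 12.0 min. So I asked how long a run idles, how long a turn of the catalyst takes, and how many turns the flask's hour holds.

| setting | delta | theta | flask |
|---|---|---|---|
| substrate | 0.10 M | 0.10 M | 0.10 M |
| gas | 40 mM (held) | 40 mM (held) | 40 mM (held) |
| free catalyst | 0.20 mM | 0.31 mM | 0.41 mM |
| remark | run made earlier | run made earlier |  |
| time |  |  | 1.0 h |

| run | time / min | target / % |
|---|---|---|
| delta | 6.00 | 0.7 |
| delta | 8.00 | 1.0 |
| delta | 12.0 | 1.4 |
| delta | 20.0 | 2.2 |
| delta | 30.0 | 6.0 |
| delta | 50.0 | 10.9 |
| delta | 80.0 | 19.6 |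
| theta | 6.00 | 0.2 |
| theta | 8.00 | 0.9 |
| theta | 12.0 | 2.2 |
| theta | 20.0 | 4.4 |
| theta | 30.0 | 7.0 |
| theta | 50.0 | 15.4 |
| theta | 80.0 | 28.0 |

(readings scatter by 0.5 percentage points)

- at the start none of the gas is in solution

- ash: doubling the amount of free catalyst, all else as stated
- elm: doubling the saturation concentration of gas, all else as stated
- cedar: doubling the transfer coefficient of the gas, all else as stated

- target at 1.0 h, in percent of the substrate charged
- the change that raises the amount of target at 1.0 h, in percent of the substrate charged most ("none" if none brings more than 2 percentage points) (ash / elm / cedar / none)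
- amount of target at 1.0 h, in percent of the substrate charged, after ash

From 30.0 min to 80.0 min the target grew by 0.00272 /min of the charge in delta and 0.00420 /min in theta. Projected back, these lines reach zero at 7.94 min and 13.3 min, so I took their mean, 10.6 min, as the lag.

I defined the turn time (turnover time, the inverse of the turnover frequency) as the catalyst's fraction of the charge divided by that growth: 0.735 min in delta and 0.738 min in theta, the same within the readings.

By my count the flask's hour, less the lag, held 67.1 turns, each worth 0.410% of the charge, so I committed to 27.5%. Doubling the catalyst gave 55.0% by this count, an untested extrapolation. Both runs held 40 mM of gas, so I had no count for elm or cedar.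

The forecast gave 26%, chose elm, and put ash at 43%, a figure lower than my count for ash: “Doubling catalyst should give less than double the rate”.

The flask gave 22.8%; elm gained 13 percentage points, cedar 11 points and ash 6.6 points, reaching 29.3%.

    substrate + free catalyst → catalyst intermediate A (k = 100 /M/min)
    reagent + catalyst intermediate A → catalyst intermediate B (k = 240 /M/min)
    catalyst intermediate B → catalyst intermediate C (k = 10.0 /min)
    catalyst intermediate C ⇌ released group + catalyst intermediate D (K = 6.70 M, k = 13.0 /min)
    catalyst intermediate D ⇌ free catalyst + target (K = 0.110 M, k = 33.0 /min)
    gas ⇌ reagent, rate k6*(csat - [reagent]) (kL = 0.0150 /min)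

At 1.00 h catalyst intermediate A, the resting state, held 59.3% of the flask's catalyst. From 0.500 h to 1.0 h the flask's turn time was 0.914 min, longer than the 0.735 min read from delta. A neighbour charged with 1.6 × 10⁻⁴ M of free catalyst counted 10.7% and gave 12.0%.

(The numbers in the tables stem from a simulated flask from invented constants; noise was put on by code.)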